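All runs are calculated from invented constants.

Start from the leftover: starting material, the limiting reagent, reads 0.3 % at 720 min in the south-east run, less than the scatter of 0.5 percentage points, so read the end of this flask as a plateau.

all flasks: free catalyst 0.5 mol%; temperature 25 °C

| flask | starting material | remark | time |
|---|---|---|---|
| south-east | 1.5 M | the very flask that is asked about, followed so far |  |
| south-west | 1 M | run made earlier |  |
| flask | 1.5 M |  | 12 h |

Note that both runs share one loading and differ in charge, so together they show what the charge does.

| run | time / min | product / % | starting material / % |
|---|---|---|---|
| south-east | 60.0 | 33.8 | 22.9 |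
| south-east | 80.0 | 41.0 | 14.6 |
| south-east | 120 | 49.5 | 5.4 |
| south-east | 180 | 55.0 | 0.5 |
| south-east | 300 | 55.1 | 0 |
| south-east | 480 | 55.5 | 0 |
| south-east | 720 | 55.9 | 0.3 |
| south-west | 5.00 | 3.0 | 91.2 |
| south-west | 10.0 | 5.5 | 80.9 |
| south-west | 15.0 | 8.9 | 73.4 |
| south-west | 20.0 | 11.5 | 67.7 |
| south-west | 25.0 | 13.7 | 61.7 |
| south-west | 30.0 | 17.7 | 55.1 |

(each reading ± 0.5 percentage points)

Count product per catalyst first: the south-east run made 1.13 min⁻¹ up to 60.0 min, and the south-west run 1.18 min⁻¹ up to 30.0 min, about the same pace. So take the product rate in M per minute as growing with the charge.

Then read the plateau of the south-east run, whose last three readings average 55.5 %. Use the even split as the zero of the scale and define the split ratio, the missing part over the product at the end: it is 0.802, against 1 for an even split.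

Now see when the loss happens. In the south-east run, product reads 43.8 % of what was consumed up to 60.0 min, but 89.7 % from there to 120 min. Take the loss, as my own reckoning, to follow the square of [starting material]. Take the pace per catalyst as steady as well. Loss and turnover then match at a concentration growing as the square root of the charge, so estimate that, at one loading and temperature, the split ratio grows roughly as that root too.

- product, in percent of the starting material first charged, at 12 h
- the remedy with the largest gain of product, or "none" below 2 percentage points (teal / grey / red / amber / none)
- product present, with what was taken out counted in, in percent of the starting material first charged, after teal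
- product present, with what was taken out counted in, in percent of the starting material first charged, after red

- teal: change nothing and wait 4.0 h more
- grey: at 12 h take out 90 % of the product then present, then wait 4.0 h
- red: at 12 h raise the temperature by 25 K, then wait 4.0 h
- amber: at 12 h add free catalyst, 100 % of the amount charged, then wait 4.0 h

- what is taken out of product is counted as made
- what was read earlier has a scatter of 0.5 percentage points, one standard deviation
- additions bring no volume worth counting

My answer is therefore 55.5 % now and after teal and red, with no remedy, since the leftover is below the margin and I take the missing part as lost for good.

The forecast gives 55.5 %, 55.7 % after teal, 56 % after red and none as the best remedy, for removing product or adding catalyst has “nothing to act on, since no starting material remains”.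

The flask gives 55.4 %, 55.4 % after teal, 55.4 % after red, and none.

    starting material + free catalyst → catalyst intermediate A (k = 260 L mol⁻¹ h⁻¹, Ea = 44.0 kJ mol⁻¹)
    catalyst intermediate A → catalyst intermediate B (k = 190 h⁻¹, Ea = 70.0 kJ mol⁻¹)
    catalyst intermediate B → free catalyst + product (k = 250 h⁻¹, Ea = 83.0 kJ mol⁻¹)
    2 starting material → homo dimer (k = 0.450 L mol⁻¹ h⁻¹, Ea = 71.0 kJ mol⁻¹)
    (constants at 25 °C)

The missing part is homo dimer, counted by the starting material it holds: 44.6 % beside 55.4 % of product at 720 min, so this flask's split ratio stands at 0.805. Carry it to the neighbour flask with 2.5 M of starting material, at the same loading and time: multiply 0.802 by the square root of 2.5 M over 1.5 M to get 1.04, just past the even split, which means 49.0 % of product. That neighbour flask gives 48.9 % of product and 51.1 % of homo dimer, with 0 % of starting material left.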